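**Retrosynthetic overview**

1. Feature: in ring B, C1 carries H, the 3,4-dimethoxyphenyl ring and C8a of ring A, so it can be made as a diaryl carbene carbon. C2 is an allylic CH2 of the C3=C4 side chain and lies beside C1 when that alkene is E.
2. Key disconnection C1–C2: an enantioselective intramolecular 1,6 C–H insertion of the rhodium carbene from diaryldiazomethane 15 closes ring B last and sets C1 and C2 together. Ring A and the pendant aryl ring come from the starting materials.
3. 15 ⇐ hydrazone 14 ⇐ diaryl ketone 13 ⇐ aryl bromide 9 + veratraldehyde (C1–C8a by aryllithium addition, then oxidation). 9 ⇐ aldehyde 3 + phosphonate 6 (C3=C4 by Horner–Wadsworth–Emmons olefination, then reduction and silylation). 3 ⇐ 4-(benzyloxy)-3-hydroxybenzaldehyde by bromination between OH and CHO.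
4. Spectator groups: O8 is a triisopropylsilyl ether during the carbene step, because an O-methyl group there would place C–H bonds 1,5 to the carbene; it is methylated afterwards. O7 and O9 are benzyl ethers, because an ester at C9 would not pass the hydride, aryllithium and hydrazine steps; they fall together at the end. O10 is a silyl ether until the late oxidation to the aldehyde.

Key step: step 10

**Remarks on the chemistry**

- Locants C1–C10 are those of ring B of the target: C1 aryl-bearing CH, C2 CH bearing C9, C3 bearing C10, C4 alkene CH, O7 free OH, O8 methyl ether. Names of cyclised compounds use this 1,2-dihydronaphthalene numbering.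
- 4-(Benzyloxy)-3-hydroxybenzaldehyde, triethyl phosphonoacetate, benzyl 2-bromoethyl ether and veratraldehyde are taken as catalogue compounds.
- The sense of induction of the new insertion cannot be read from precedent. The route is written with whichever enantiomer of Rh2(PTAD)4 delivers the (1S,2R) series.

**Route**

Step 1
Reactants: 1 4-(benzyloxy)-3-hydroxybenzaldehyde
Product: 2 4-(benzyloxy)-2-bromo-3-hydroxybenzaldehyde
Conditions: Br2 (1.05 equiv), NaOAc, iron powder (cat.), AcOH, 15–25 °C
Reagents that add atoms: bromine, BrBr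
Why: Electrophilic aromatic bromination directed by the free phenol, which in 3-hydroxy-4-alkoxybenzaldehydes goes to the position between OH and CHO (the future C8a), while NaOAc buffers HBr so that the benzyl ether stays.

Step 2
Reactants: 2 4-(benzyloxy)-2-bromo-3-hydroxybenzaldehyde
Product: 3 4-(benzyloxy)-2-bromo-3-[(triisopropylsilyl)oxy]benzaldehyde
Conditions: i-Pr3SiOTf, 2,6-lutidine, CH2Cl2, 0 °C → rt
Reagents that add atoms: triisopropylsilyl triflate, CC(C)[Si](OS(=O)(=O)C(F)(F)F)(C(C)C)C(C)C
Why: O-Silylation of a hindered phenol by the silyl triflate gives an ether that resists the bases, hydride, aryllithium and hydrazine of the later steps and has no C–H bond on the atom next to oxygen.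

Step 3
Reactants: 4 triethyl phosphonoacetate; 5 benzyl 2-bromoethyl ether
Product: 6 ethyl 4-(benzyloxy)-2-(diethoxyphosphoryl)butanoate (racemic)
Conditions: NaH, DMF, 0 → 60 °C
Reagents that add atoms: none
Why: SN2 C-alkylation of the sodium phosphonoacetate carbanion by a primary bromide, with a small excess of 4 to hold back dialkylation.

Step 4
Reactants: 3 4-(benzyloxy)-2-bromo-3-[(triisopropylsilyl)oxy]benzaldehyde; 6 ethyl 4-(benzyloxy)-2-(diethoxyphosphoryl)butanoate
Product: 7 ethyl (2E)-2-[2-(benzyloxy)ethyl]-3-{4-(benzyloxy)-2-bromo-3-[(triisopropylsilyl)oxy]phenyl}prop-2-enoate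
Conditions: NaH, THF, 0 → 45 °C
Reagents that add atoms: none
Why: Horner–Wadsworth–Emmons olefination with an α-alkylphosphonoacetate and an aryl aldehyde should favour the E ester (aryl trans to CO2Et, cis to the CH2CH2OBn arm), the geometry that later holds C2 beside C1, and any Z ester is removed by chromatography here.

Step 5
Reactants: 7 ethyl (2E)-2-[2-(benzyloxy)ethyl]-3-{4-(benzyloxy)-2-bromo-3-[(triisopropylsilyl)oxy]phenyl}prop-2-enoate
Product: 8 (2E)-2-[2-(benzyloxy)ethyl]-3-{4-(benzyloxy)-2-bromo-3-[(triisopropylsilyl)oxy]phenyl}prop-2-en-1-ol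
Conditions: i-Bu2AlH (2.5 equiv), CH2Cl2, −78 → −20 °C; aq. Rochelle salt
Reagents that add atoms: none
Why: 1,2-Reduction of the conjugated ester by the aluminium hydride gives the allylic alcohol without touching the aryl bromide, the alkene geometry or the ethers.

Step 6
Reactants: 8 (2E)-2-[2-(benzyloxy)ethyl]-3-{4-(benzyloxy)-2-bromo-3-[(triisopropylsilyl)oxy]phenyl}prop-2-en-1-ol
Product: 9 tert-butyldimethylsilyl ether of 8
Conditions: t-BuMe2SiCl, imidazole, DMF, rt
Reagents that add atoms: tert-butyldimethylsilyl chloride, CC(C)(C)[Si](C)(C)Cl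
Why: Standard silylation of a primary alcohol, which keeps the C2–H bonds electron-rich (no acceptor on C3) for the later hydride-like transfer.

Step 7
Reactants: 9 tert-butyldimethylsilyl ether of 8; 10 veratraldehyde
Product: 12 racemic {3-(benzyloxy)-6-[(1E)-4-(benzyloxy)-2-{[(tert-butyldimethylsilyl)oxy]methyl}but-1-en-1-yl]-2-[(triisopropylsilyl)oxy]phenyl}(3,4-dimethoxyphenyl)methanol, via aryllithium 11 (not isolated)
Conditions: n-BuLi (1.05 equiv), THF, −90 °C, 5 min; 10, −90 → −78 °C; AcOH, −78 °C
Reagents that add atoms: none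
Why: Bromine–lithium exchange followed by 1,2-addition of the aryllithium to the aldehyde forms the C1–C8a bond, the short time at −90 °C and the cold acidic quench holding back silyl migration and proton transfer from the neighbouring allylic CH2, and the carbinol may be racemic because C1 becomes sp2 in the next step.

Step 8
Reactants: 12 racemic diarylmethanol
Product: 13 {3-(benzyloxy)-6-[(1E)-4-(benzyloxy)-2-{[(tert-butyldimethylsilyl)oxy]methyl}but-1-en-1-yl]-2-[(triisopropylsilyl)oxy]phenyl}(3,4-dimethoxyphenyl)methanone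
Conditions: Dess–Martin periodinane, NaHCO3, CH2Cl2, 0 °C → rt
Reagents that add atoms: none
Why: Dess–Martin oxidation of the hindered doubly benzylic alcohol to the diaryl ketone under buffered conditions that leave silyl ethers, benzyl ethers and the alkene alone.

Step 9
Reactants: 13 diaryl ketone
Product: 14 hydrazone of 13 (C=N–NH2 at C1, either C=N geometry)
Conditions: N2H4·H2O (30 equiv), AcOH (cat.), EtOH, 90 °C, sealed tube, argon
Reagents that add atoms: hydrazine (used as the hydrate), NN
Why: Hydrazone formation by condensation, for which the ketone between O8 and the alkenyl group needs excess hydrazine and heat, conditions the substrate tolerates because it carries only ethers and silyl ethers and no ester.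

Step 10
Reactants: 14 hydrazone of 13
Product: 16 (1S,2R)-7-(benzyloxy)-2-[(benzyloxy)methyl]-3-{[(tert-butyldimethylsilyl)oxy]methyl}-1-(3,4-dimethoxyphenyl)-8-[(triisopropylsilyl)oxy]-1,2-dihydronaphthalene (1,2-trans), via diaryldiazomethane 15 (not isolated)
Conditions: MnO2 (activated, 10 equiv), CH2Cl2, 0 °C, dark; filtration under argon; filtrate added slowly to Rh2(PTAD)4 [dirhodium tetrakis(1-adamantyl-N-phthalimidoacetate)] (1 mol%; enantiomer chosen for (1S,2R)-16), CH2Cl2, −20 → 0 °C
Reagents that add atoms: none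
Why: Proposed new method: MnO2 dehydrogenates the hydrazone to diaryldiazomethane 15, the dirhodium tetracarboxylate expels N2 to give a donor/donor rhodium carbene at C1, and this carbene takes one hydrogen of the allylic C2 methylene through a three-centre, hydride-transfer-like transition state while the C1–C2 bond forms with retention at C2. The closest known reaction type is the dirhodium-carboxylate-catalysed intramolecular C–H insertion of diaryl carbenes that gives 2,3-dihydrobenzofurans, indanes and isochromans; a 1,6-insertion into an allylic C–H bond with no heteroatom beside it has not been shown. Ring B closes in the 1,6-insertion mode through a six-membered half-chair in which C8a, C4a, C4 and C3 are already fixed by ring A and the E alkene, so that only the cis-held C2 hydrogens can reach C1. C1 and C2 are created in the same event: the chiral carboxylate ligands choose between the two enantiotopic C2 hydrogens and so the carbene face, and the trans relation is expected because the aryl group on C1 is pushed pseudoaxial by the peri O8–silyl group and the C9 arm on C2 pseudoaxial by A(1,2) strain with C10, which places them anti. Chemoselectivity rests on the substrate: O8 carries silicon instead of a methyl group so that no C–H bond sits 1,5 to the carbene, C10 is trans to ring A and cannot reach C1, attack on C3=C4 would need a fused four-membered ring, insertion at C9 would need a seven-membered transition state, and the fully substituted C3 terminus blocks 1,7-electrocyclisation of the o-alkenyl diazo compound. The trans assignment is to be checked by the H1–H2 coupling and NOE contacts before the material is carried on.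

Step 11
Reactants: 16 (1S,2R)-insertion product
Product: 18 [(1S,2R)-7-(benzyloxy)-2-[(benzyloxy)methyl]-1-(3,4-dimethoxyphenyl)-8-methoxy-1,2-dihydronaphthalen-3-yl]methanol, via phenol 17 (not isolated)
Conditions: Bu4NF (3 equiv), THF, 0 °C → rt; then K2CO3, MeI, DMF, rt
Reagents that add atoms: iodomethane, CI
Why: Fluoride cleaves both the aryl triisopropylsilyl ether and the primary tert-butyldimethylsilyl ether, and in the Williamson methylation only the phenoxide is alkylated under carbonate conditions while the allylic alcohol and both stereocenters stay as they are.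

Step 12
Reactants: 18 allylic alcohol
Product: 19 (1S,2R)-7-(benzyloxy)-2-[(benzyloxy)methyl]-1-(3,4-dimethoxyphenyl)-8-methoxy-1,2-dihydronaphthalene-3-carbaldehyde
Conditions: MnO2 (activated, 15 equiv), CH2Cl2, rt
Reagents that add atoms: none
Why: Selective MnO2 oxidation of the allylic alcohol to the conjugated aldehyde, with O9 still benzylated so that no lactol can form and be over-oxidised, and with C2 unable to enolise towards the new carbonyl.

Step 13
Reactants: 19 dibenzyl enal
Product: 20 vitekwangin B
Conditions: BCl3 (6 equiv), pentamethylbenzene (8 equiv), CH2Cl2, −78 → −40 °C; then H2O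
Reagents that add atoms: none
Why: Lewis-acid debenzylation with pentamethylbenzene as a non-basic benzyl-cation scavenger removes the aryl and the alkyl benzyl ether at low temperature, where aryl methyl ethers survive, and, unlike hydrogenolysis, leaves the C3=C4 bond and the aldehyde unreduced.

**Compound list**

1 | 4-(benzyloxy)-3-hydroxybenzaldehyde | O=Cc1ccc(OCc2ccccc2)c(O)c1 | starting material
2 | 4-(benzyloxy)-2-bromo-3-hydroxybenzaldehyde | O=Cc1ccc(OCc2ccccc2)c(O)c1Br | intermediate
3 | 4-(benzyloxy)-2-bromo-3-[(triisopropylsilyl)oxy]benzaldehyde | O=Cc1ccc(OCc2ccccc2)c(O[Si](C(C)C)(C(C)C)C(C)C)c1Br | intermediate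
4 | triethyl phosphonoacetate | CCOC(=O)CP(=O)(OCC)OCC | starting material
5 | benzyl 2-bromoethyl ether | BrCCOCc1ccccc1 | starting material
6 | ethyl 4-(benzyloxy)-2-(diethoxyphosphoryl)butanoate (racemic) | CCOC(=O)C(CCOCc1ccccc1)P(=O)(OCC)OCC | intermediate
7 | ethyl (2E)-2-[2-(benzyloxy)ethyl]-3-{4-(benzyloxy)-2-bromo-3-[(triisopropylsilyl)oxy]phenyl}prop-2-enoate | CCOC(=O)/C(CCOCc1ccccc1)=C/c1ccc(OCc2ccccc2)c(O[Si](C(C)C)(C(C)C)C(C)C)c1Br | intermediate
8 | (2E)-2-[2-(benzyloxy)ethyl]-3-{4-(benzyloxy)-2-bromo-3-[(triisopropylsilyl)oxy]phenyl}prop-2-en-1-ol | OC/C(CCOCc1ccccc1)=C/c1ccc(OCc2ccccc2)c(O[Si](C(C)C)(C(C)C)C(C)C)c1Br | intermediate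
9 | tert-butyldimethylsilyl ether of 8 (aryl bromide with the E side chain) | CC(C)(C)[Si](C)(C)OC/C(CCOCc1ccccc1)=C/c1ccc(OCc2ccccc2)c(O[Si](C(C)C)(C(C)C)C(C)C)c1Br | intermediate
10 | veratraldehyde (3,4-dimethoxybenzaldehyde) | COc1ccc(C=O)cc1OC | starting material
11 | aryllithium from 9 (Li in place of Br) | CC(C)(C)[Si](C)(C)OC/C(CCOCc1ccccc1)=C/c1ccc(OCc2ccccc2)c(O[Si](C(C)C)(C(C)C)C(C)C)c1[Li] | intermediate
12 | racemic {3-(benzyloxy)-6-[(1E)-4-(benzyloxy)-2-{[(tert-butyldimethylsilyl)oxy]methyl}but-1-en-1-yl]-2-[(triisopropylsilyl)oxy]phenyl}(3,4-dimethoxyphenyl)methanol | COc1ccc(C(O)c2c(/C=C(/CO[Si](C)(C)C(C)(C)C)CCOCc3ccccc3)ccc(OCc3ccccc3)c2O[Si](C(C)C)(C(C)C)C(C)C)cc1OC | intermediate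
13 | diaryl ketone corresponding to 12 (methanone) | COc1ccc(C(=O)c2c(/C=C(/CO[Si](C)(C)C(C)(C)C)CCOCc3ccccc3)ccc(OCc3ccccc3)c2O[Si](C(C)C)(C(C)C)C(C)C)cc1OC | intermediate
14 | hydrazone of 13 | COc1ccc(C(=NN)c2c(/C=C(/CO[Si](C)(C)C(C)(C)C)CCOCc3ccccc3)ccc(OCc3ccccc3)c2O[Si](C(C)C)(C(C)C)C(C)C)cc1OC | intermediate
15 | diaryldiazomethane from 14 (key-step precursor) | COc1ccc(C(=[N+]=[N-])c2c(/C=C(/CO[Si](C)(C)C(C)(C)C)CCOCc3ccccc3)ccc(OCc3ccccc3)c2O[Si](C(C)C)(C(C)C)C(C)C)cc1OC | intermediate
16 | (1S,2R)-7-(benzyloxy)-2-[(benzyloxy)methyl]-3-{[(tert-butyldimethylsilyl)oxy]methyl}-1-(3,4-dimethoxyphenyl)-8-[(triisopropylsilyl)oxy]-1,2-dihydronaphthalene, 1,2-trans (key-step product) | COc1ccc([C@H]2c3c(ccc(OCc4ccccc4)c3O[Si](C(C)C)(C(C)C)C(C)C)C=C(CO[Si](C)(C)C(C)(C)C)[C@@H]2COCc2ccccc2)cc1OC | intermediate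
17 | (1S,2R)-7-(benzyloxy)-2-[(benzyloxy)methyl]-1-(3,4-dimethoxyphenyl)-3-(hydroxymethyl)-1,2-dihydronaphthalen-8-ol | COc1ccc([C@H]2c3c(ccc(OCc4ccccc4)c3O)C=C(CO)[C@@H]2COCc2ccccc2)cc1OC | intermediate
18 | [(1S,2R)-7-(benzyloxy)-2-[(benzyloxy)methyl]-1-(3,4-dimethoxyphenyl)-8-methoxy-1,2-dihydronaphthalen-3-yl]methanol | COc1ccc([C@H]2c3c(ccc(OCc4ccccc4)c3OC)C=C(CO)[C@@H]2COCc2ccccc2)cc1OC | intermediate
19 | (1S,2R)-7-(benzyloxy)-2-[(benzyloxy)methyl]-1-(3,4-dimethoxyphenyl)-8-methoxy-1,2-dihydronaphthalene-3-carbaldehyde | COc1ccc([C@H]2c3c(ccc(OCc4ccccc4)c3OC)C=C(C=O)[C@@H]2COCc2ccccc2)cc1OC | intermediate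
20 | vitekwangin B, (1S,2R)-1-(3,4-dimethoxyphenyl)-7-hydroxy-2-(hydroxymethyl)-8-methoxy-1,2-dihydronaphthalene-3-carbaldehyde | COc1ccc([C@H]2c3c(ccc(O)c3OC)C=C(C=O)[C@@H]2CO)cc1OC | target

**Step count and risks**

Total step count: 13. Longest linear sequence: 12 steps (1 → 20 through steps 1, 2 and 4–13); step 3 is a one-step side branch.

Steps most likely to fail:

1. Step 10 (new method). Decomposition of 15 at the doubly ortho-substituted diazo carbon may be slow, so azine formation or thermal closure of the diazo compound could take over. The carbene may insert into a Si–C–H or a C9–H bond instead. The hydride-transfer character of the step may deliver the cis ring or poor discrimination of the two C2 hydrogens.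
 Fallback by known chemistry: ring B is closed at C3=C4 by aldol condensation after C1 and C2 have been set by an oxazolidinone auxiliary. It sets out from 2 and comes back at 19.
 - Phenol 2 is methylated (MeI, K2CO3, DMF) to 4-(benzyloxy)-2-bromo-3-methoxybenzaldehyde F1, and the aldehyde is masked (ethylene glycol, TsOH, toluene, reflux) as 2-[4-(benzyloxy)-2-bromo-3-methoxyphenyl]-1,3-dioxolane F2.
 - 3,4-Dimethoxycinnamic acid is joined to (S)-4-benzyloxazolidin-2-one (pivaloyl chloride, Et3N, LiCl, THF) to give (S)-4-benzyl-3-[(2E)-3-(3,4-dimethoxyphenyl)prop-2-enoyl]oxazolidin-2-one F3.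
 - The Grignard reagent from F2 (Mg, THF) with CuBr·SMe2 adds 1,4 to F3 from the face away from the benzyl group and gives the (3S)-3,3-diarylpropanoyl imide F4, which fixes C1.
 - The sodium enolate (NaN(SiMe3)2, THF, −78 °C) is allylated with allyl iodide, again anti to the auxiliary, to the (2S,3S)-2-allyl imide F5, which fixes C2 in the arrangement that becomes the trans ring.
 - LiBH4 (Et2O, H2O, 0 °C) gives (2S,3S)-2-allyl-3,3-diarylpropan-1-ol F6 and returns the auxiliary, and NaH/BnBr gives the benzyl ether F7.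
 - OsO4 (cat.)/NaIO4/2,6-lutidine cleaves the vinyl group to the (3S,4S)-4,4-diaryl-3-[(benzyloxy)methyl]butanal F8.
 - Aqueous HCl in THF frees the aryl aldehyde to give the dialdehyde F9, which with pyrrolidine/AcOH undergoes intramolecular aldol condensation (C3 onto the aryl aldehyde carbon C4, then loss of water) to 19. Step 13 follows.

2. Step 9. Condensation at the ketone flanked by O8 and the alkenyl group may stall, and long heating with hydrazine may strip the aryl silyl ether.
 Fallback, from 13 back to 14: thionation with Lawesson's reagent (toluene, 90 °C) gives the diaryl thioketone F10. Thioketones exchange sulfur for the hydrazone nitrogen at room temperature (N2H4·H2O, THF/EtOH), so the hindered carbonyl addition is avoided.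

3. Step 7. The aryllithium may be quenched by proton transfer from the neighbouring allylic CH2, may undergo oxygen-to-carbon silyl shift, or may add too slowly to the aldehyde because both ortho positions are occupied.
 Fallback, from 9 directly to 13: carbonylative Suzuki–Miyaura coupling of bromide 9 with (3,4-dimethoxyphenyl)boronic acid under CO (Pd(OAc)2, di(1-adamantyl)-n-butylphosphine, K2CO3, toluene, 100 °C, 5 bar). This needs no carbanion and also replaces step 8.

**Further compounds**

F1 | step 10 | 4-(benzyloxy)-2-bromo-3-methoxybenzaldehyde | COc1c(Br)c(C=O)ccc1OCc1ccccc1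
F2 | step 10 | 2-[4-(benzyloxy)-2-bromo-3-methoxyphenyl]-1,3-dioxolane | COc1c(Br)c(C2OCCO2)ccc1OCc1ccccc1
F3 | step 10 | (S)-4-benzyl-3-[(2E)-3-(3,4-dimethoxyphenyl)prop-2-enoyl]oxazolidin-2-one | COc1ccc(/C=C/C(=O)N2[C@@H](Cc3ccccc3)COC2=O)cc1OC
F4 | step 10 | (S)-4-benzyl-3-{(3S)-3-[3-(benzyloxy)-6-(1,3-dioxolan-2-yl)-2-methoxyphenyl]-3-(3,4-dimethoxyphenyl)propanoyl}oxazolidin-2-one | COc1ccc([C@H](CC(=O)N2[C@@H](Cc3ccccc3)COC2=O)c2c(C3OCCO3)ccc(OCc3ccccc3)c2OC)cc1OC
F5 | step 10 | (2S,3S)-2-allyl derivative of F4 | COc1ccc([C@H]([C@H](CC=C)C(=O)N2[C@@H](Cc3ccccc3)COC2=O)c2c(C3OCCO3)ccc(OCc3ccccc3)c2OC)cc1OC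
F6 | step 10 | (2S,3S)-2-allyl-3-[3-(benzyloxy)-6-(1,3-dioxolan-2-yl)-2-methoxyphenyl]-3-(3,4-dimethoxyphenyl)propan-1-ol | COc1ccc([C@H]([C@H](CC=C)CO)c2c(C3OCCO3)ccc(OCc3ccccc3)c2OC)cc1OC
F7 | step 10 | benzyl ether of F6 | COc1ccc([C@H]([C@H](CC=C)COCc2ccccc2)c2c(C3OCCO3)ccc(OCc3ccccc3)c2OC)cc1OC
F8 | step 10 | (3S,4S)-4-[3-(benzyloxy)-6-(1,3-dioxolan-2-yl)-2-methoxyphenyl]-3-[(benzyloxy)methyl]-4-(3,4-dimethoxyphenyl)butanal | COc1ccc([C@H]([C@H](CC=O)COCc2ccccc2)c2c(C3OCCO3)ccc(OCc3ccccc3)c2OC)cc1OC
F9 | step 10 | (3S,4S)-4-[3-(benzyloxy)-6-formyl-2-methoxyphenyl]-3-[(benzyloxy)methyl]-4-(3,4-dimethoxyphenyl)butanal | COc1ccc([C@H]([C@H](CC=O)COCc2ccccc2)c2c(C=O)ccc(OCc3ccccc3)c2OC)cc1OC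
F10 | step 9 | diaryl thioketone corresponding to 13 (C=S at C1) | COc1ccc(C(=S)c2c(/C=C(/CO[Si](C)(C)C(C)(C)C)CCOCc3ccccc3)ccc(OCc3ccccc3)c2O[Si](C(C)C)(C(C)C)C(C)C)cc1OC
F0 | step 7 | none | none
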